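**Assumption:** the target has no stereocentre, and its only non-ring C=C carries two identical methyl groups, so there is no enantiomer or E/Z isomer to control. "Single enantiomer" is read as the single constitution drawn.

## Retrosynthetic overview

1. Target 15 ⇐ bis-silyl flavonol 14 ⇐ flavone 11: the 3-OH is installed last by C3–H lithiation/borylation/oxidation of the intact flavone, not by the usual Claisen–Schmidt chalcone / Algar–Flynn–Oyamada sequence.
2. Flavone 11 ⇐ iodophenol 5 + CO + aryl alkyne 8: one carbonylative Sonogashira annulation makes C4a–C4, C4–C3 and O1–C2, so ring C is formed last, between finished rings A and B.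
3. Iodophenol 5 ⇐ symmetric phenol 4 ⇐ arene 2 ⇐ 2-methoxyresorcinol 1: sterically controlled Ir C–H borylation/oxidation places the phenol oxygen. The mirror symmetry of 4 makes its two ortho positions identical, which fixes 6-OMe rather than 8-OMe.
4. Alkyne 8 ⇐ 4-hydroxybenzaldehyde 6 by prenylation and Ohira–Bestmann homologation. The prenyl ether is carried from the start, so later steps avoid acid, hydrogenation and electrophilic oxidants, and the TIPS groups leave with buffered fluoride.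

## Route

Step 1
Reactants: 1 2-methoxyresorcinol (2-methoxybenzene-1,3-diol)
Product: 2 1,3-bis(triisopropylsilyloxy)-2-methoxybenzene
Conditions: TIPSCl (2.4 equiv), imidazole (5 equiv), DMF, 40 °C
Reagents that add atoms: chlorotriisopropylsilane (TIPSCl), CC(C)[Si](Cl)(C(C)C)C(C)C
Why: Standard imidazole-mediated O-silylation of both phenols; TIPS is chosen because aryl TIPS ethers survive amines, LDA and mild basic peroxide and are removed at the end without acid.

Step 2
Reactants: 2 1,3-bis(triisopropylsilyloxy)-2-methoxybenzene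
Product: 4 4-methoxy-3,5-bis(triisopropylsilyloxy)phenol, via aryl pinacol boronate 3 (not isolated)
Conditions: [Ir(OMe)(cod)]2 (1.5 mol %), dtbpy (3 mol %), B2pin2 (0.6 equiv), THF, 80 °C; then NaBO3·4H2O, THF/H2O, rt
Reagents that add atoms: bis(pinacolato)diboron, CC1(C)OB(OC1(C)C)B1OC(C)(C)C(C)(C)O1 (its Bpin is held only in 3); sodium perborate, [Na+].[O-]OB=O (gives the phenol oxygen)
Why: Sterically governed Ir-catalysed Hartwig–Miyaura C–H borylation attacks only C5, the one C–H without an ortho substituent, and perborate then oxidises the C–B bond to C–OH in the same pot (one-pot borylation/oxidation).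

Step 3
Reactants: 4 4-methoxy-3,5-bis(triisopropylsilyloxy)phenol
Product: 5 2-iodo-4-methoxy-3,5-bis(triisopropylsilyloxy)phenol
Conditions: NIS (1.0 equiv), MeCN, −20 → 0 °C, dark
Reagents that add atoms: N-iodosuccinimide, O=C1CCC(=O)N1I
Why: Electrophilic aromatic iodination at the only free ring positions, which are equivalent by symmetry and activated (ortho to OH, ortho/para to the silyloxy groups), so a single mono-iodide is possible with one equivalent at low temperature.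

Step 4
Reactants: 6 4-hydroxybenzaldehyde
Product: 7 4-(3-methylbut-2-enyloxy)benzaldehyde
Conditions: prenyl bromide (1.2 equiv), K2CO3, acetone, reflux
Reagents that add atoms: 1-bromo-3-methylbut-2-ene (prenyl bromide), CC(C)=CCBr
Why: Williamson ether synthesis (SN2 O-alkylation of the phenoxide with a primary allylic bromide).

Step 5
Reactants: 7 4-(3-methylbut-2-enyloxy)benzaldehyde
Product: 8 1-ethynyl-4-(3-methylbut-2-enyloxy)benzene
Conditions: Ohira–Bestmann reagent (1.3 equiv), K2CO3 (2 equiv), MeOH, rt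
Reagents that add atoms: dimethyl (1-diazo-2-oxopropyl)phosphonate (Ohira–Bestmann reagent), COP(=O)(OC)C(=[N+]=[N-])C(C)=O
Why: Ohira–Bestmann (Seyferth–Gilbert) homologation converts the aldehyde into the terminal alkyne under mild basic conditions that leave the prenyl ether untouched.

Step 6
Reactants: 5 2-iodo-4-methoxy-3,5-bis(triisopropylsilyloxy)phenol, 8 1-ethynyl-4-(3-methylbut-2-enyloxy)benzene (1.3 equiv)
Product: 11 6-methoxy-2-[4-(3-methylbut-2-enyloxy)phenyl]-5,7-bis(triisopropylsilyloxy)-4H-chromen-4-one, via ynone 9 (not isolated), via enaminone 10 (not isolated)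
Conditions: PdCl2(dppf) (5 mol %), CO (5 bar), Et2NH/THF, 60 °C, no copper
Reagents that add atoms: carbon monoxide, [C-]#[O+] (becomes C4=O); diethylamine, CCNCC (held only in 10, released again)
Why: Carbonylative Sonogashira annulation: oxidative addition into C–I, CO insertion and copper-free alkynylation give ynone 9, Et2NH adds in conjugate fashion to give enaminone 10, and the ortho phenol displaces the amine in a 6-endo addition–elimination, which delivers the flavone rather than the aurone.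

Step 7
Reactants: 11 6-methoxy-2-[4-(3-methylbut-2-enyloxy)phenyl]-5,7-bis(triisopropylsilyloxy)-4H-chromen-4-one
Product: 14 3-hydroxy-6-methoxy-2-[4-(3-methylbut-2-enyloxy)phenyl]-5,7-bis(triisopropylsilyloxy)-4H-chromen-4-one, via 3-lithioflavone 12 (not isolated), via lithium borate 13 (not isolated)
Conditions: B(OiPr)3 (2 equiv), LDA (1.5 equiv), THF, −78 °C (in situ trap); then NaBO3·4H2O, H2O, 0 °C → rt, NH4Cl quench under N2
Reagents that add atoms: sodium perborate, [Na+].[O-]OB=O (gives the 3-oxygen); lithium diisopropylamide, [Li]N(C(C)C)C(C)C (Li held only in 12); triisopropyl borate, CC(C)OB(OC(C)C)OC(C)C (held only in 13)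
Why: Deprotonation–borylation–oxidation: LDA removes the vinylic C3–H next to the carbonyl, the borate present traps the 3-lithio species before it can ring-open, and perborate (which does not epoxidise the prenyl alkene) converts C–B into the enolic C3–OH.

Step 8
Reactants: 14 3-hydroxy-6-methoxy-2-[4-(3-methylbut-2-enyloxy)phenyl]-5,7-bis(triisopropylsilyloxy)-4H-chromen-4-one
Product: 15 3,5,7-trihydroxy-6-methoxy-4'-prenyloxyflavone
Conditions: TBAF (2.4 equiv), AcOH (2.4 equiv), THF, 0 °C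
Reagents that add atoms: none
Why: Fluoride-induced desilylation of both aryl TIPS ethers, buffered with AcOH so that the acid-labile prenyl ether and the base- and air-sensitive flavonol both survive.

## Compound list

1 | 2-methoxyresorcinol (2-methoxybenzene-1,3-diol) | COc1c(O)cccc1O | starting material
2 | 1,3-bis(triisopropylsilyloxy)-2-methoxybenzene | COc1c(O[Si](C(C)C)(C(C)C)C(C)C)cccc1O[Si](C(C)C)(C(C)C)C(C)C | intermediate
3 | 2-[4-methoxy-3,5-bis(triisopropylsilyloxy)phenyl]-4,4,5,5-tetramethyl-1,3,2-dioxaborolane (not isolated) | COc1c(O[Si](C(C)C)(C(C)C)C(C)C)cc(B2OC(C)(C)C(C)(C)O2)cc1O[Si](C(C)C)(C(C)C)C(C)C | intermediate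
4 | 4-methoxy-3,5-bis(triisopropylsilyloxy)phenol | COc1c(O[Si](C(C)C)(C(C)C)C(C)C)cc(O)cc1O[Si](C(C)C)(C(C)C)C(C)C | intermediate
5 | 2-iodo-4-methoxy-3,5-bis(triisopropylsilyloxy)phenol | COc1c(O[Si](C(C)C)(C(C)C)C(C)C)cc(O)c(I)c1O[Si](C(C)C)(C(C)C)C(C)C | intermediate
6 | 4-hydroxybenzaldehyde | O=Cc1ccc(O)cc1 | starting material
7 | 4-(3-methylbut-2-enyloxy)benzaldehyde | CC(C)=CCOc1ccc(C=O)cc1 | intermediate
8 | 1-ethynyl-4-(3-methylbut-2-enyloxy)benzene | C#Cc1ccc(OCC=C(C)C)cc1 | intermediate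
9 | 1-[2-hydroxy-5-methoxy-4,6-bis(triisopropylsilyloxy)phenyl]-3-[4-(3-methylbut-2-enyloxy)phenyl]prop-2-yn-1-one (not isolated) | COc1c(O[Si](C(C)C)(C(C)C)C(C)C)cc(O)c(C(=O)C#Cc2ccc(OCC=C(C)C)cc2)c1O[Si](C(C)C)(C(C)C)C(C)C | intermediate
10 | (E)-3-(diethylamino)-1-[2-hydroxy-5-methoxy-4,6-bis(triisopropylsilyloxy)phenyl]-3-[4-(3-methylbut-2-enyloxy)phenyl]prop-2-en-1-one (not isolated; geometry is erased on ring closure) | COc1c(O[Si](C(C)C)(C(C)C)C(C)C)cc(O)c(C(=O)/C=C(/N(CC)CC)c2ccc(OCC=C(C)C)cc2)c1O[Si](C(C)C)(C(C)C)C(C)C | intermediate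
11 | 6-methoxy-2-[4-(3-methylbut-2-enyloxy)phenyl]-5,7-bis(triisopropylsilyloxy)-4H-chromen-4-one | COc1c(O[Si](C(C)C)(C(C)C)C(C)C)cc2oc(-c3ccc(OCC=C(C)C)cc3)cc(=O)c2c1O[Si](C(C)C)(C(C)C)C(C)C | intermediate
12 | 3-lithio-6-methoxy-2-[4-(3-methylbut-2-enyloxy)phenyl]-5,7-bis(triisopropylsilyloxy)-4H-chromen-4-one (not isolated) | COc1c(O[Si](C(C)C)(C(C)C)C(C)C)cc2oc(-c3ccc(OCC=C(C)C)cc3)c([Li])c(=O)c2c1O[Si](C(C)C)(C(C)C)C(C)C | intermediate
13 | lithium triisopropoxy[6-methoxy-4-oxo-2-[4-(3-methylbut-2-enyloxy)phenyl]-5,7-bis(triisopropylsilyloxy)-4H-chromen-3-yl]borate (not isolated) | [Li+].COc1c(O[Si](C(C)C)(C(C)C)C(C)C)cc2oc(-c3ccc(OCC=C(C)C)cc3)c([B-](OC(C)C)(OC(C)C)OC(C)C)c(=O)c2c1O[Si](C(C)C)(C(C)C)C(C)C | intermediate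
14 | 3-hydroxy-6-methoxy-2-[4-(3-methylbut-2-enyloxy)phenyl]-5,7-bis(triisopropylsilyloxy)-4H-chromen-4-one | COc1c(O[Si](C(C)C)(C(C)C)C(C)C)cc2oc(-c3ccc(OCC=C(C)C)cc3)c(O)c(=O)c2c1O[Si](C(C)C)(C(C)C)C(C)C | intermediate
15 | 3,5,7-trihydroxy-6-methoxy-4'-prenyloxyflavone | COc1c(O)cc2oc(-c3ccc(OCC=C(C)C)cc3)c(O)c(=O)c2c1O | target

## Step count and risks

Total step count: 8. Longest linear sequence: 6 steps (1 → 2 → 4 → 5 → 11 → 14 → 15); the alkyne arm (6 → 7 → 8) is 2 steps and joins at step 6.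

**Most likely to fail, first: step 6.** The di-ortho-substituted, electron-rich iodide may give the diethylamide (aminocarbonylation), the aurone (5-exo closure) or the non-carbonylative benzofuran, and Pd(0)/amine can slowly ionise the prenyl ether. The fallback sets out from phenol 4 and comes back at flavone 11, without palladium or CO. Magnesium-mediated ortho-formylation of 4 (MgCl2, Et3N, paraformaldehyde, MeCN, reflux) gives 2-hydroxy-5-methoxy-4,6-bis(triisopropylsilyloxy)benzaldehyde F1. Alkyne 8 is deprotonated with n-BuLi (THF, −78 °C) to lithium [4-(3-methylbut-2-enyloxy)phenyl]acetylide F2, and 2.2 equivalents of it add to F1 to give racemic 1-[2-hydroxy-5-methoxy-4,6-bis(triisopropylsilyloxy)phenyl]-3-[4-(3-methylbut-2-enyloxy)phenyl]prop-2-yn-1-ol F3. MnO2 (CH2Cl2, rt) oxidises F3 to ynone 9, now isolated, and Et2NH in EtOH (rt) closes it through enaminone 10 to flavone 11.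

**Second: step 7.** The 3-lithio species can ring-open to the ynone phenoxide, and the α-boryl enone can protodeboronate back to 11. The fallback sets out from iodophenol 5 and comes back at 14; it introduces the C3 oxygen by epoxidation and therefore puts the prenyl group on afterwards. Iodophenol 5, CO and commercial 1-(benzyloxy)-4-ethynylbenzene (C#Cc1ccc(OCc2ccccc2)cc1) react under the step 6 conditions through the benzyloxy ynone F4 and the benzyloxy enaminone F5 to give 2-[4-(benzyloxy)phenyl]-6-methoxy-5,7-bis(triisopropylsilyloxy)-4H-chromen-4-one F6. Dimethyldioxirane (acetone/CH2Cl2, 0 °C) gives the racemic flavone 2,3-epoxide F7, which catalytic p-TsOH opens to 2-[4-(benzyloxy)phenyl]-3-hydroxy-6-methoxy-5,7-bis(triisopropylsilyloxy)-4H-chromen-4-one F8. Hydrogenolysis (H2, Pd/C, EtOAc, rt) gives 3-hydroxy-2-(4-hydroxyphenyl)-6-methoxy-5,7-bis(triisopropylsilyloxy)-4H-chromen-4-one F9. Prenyl bromide (1.05 equiv) with K2CO3 (1.1 equiv) in DMF at 0 °C → rt alkylates the more acidic, non-chelated 4'-OH in preference to the carbonyl-bound 3-OH and gives 14.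

**Third: step 3.** The hydroquinone-type phenol may be oxidised to the quinone or iodinated twice. The fallback sets out from phenol 4 and comes back at iodophenol 5, using directed ortho-metalation in place of electrophilic substitution. MOMCl and iPr2NEt (CH2Cl2, 0 °C) give 2-methoxy-5-(methoxymethoxy)-1,3-bis(triisopropylsilyloxy)benzene F10. s-BuLi/TMEDA (THF, −78 °C, kept cold to prevent O→C silyl migration) gives the aryllithium [2-(methoxymethoxy)-5-methoxy-4,6-bis(triisopropylsilyloxy)phenyl]lithium F11, and I2 at −78 °C gives 4-iodo-2-methoxy-5-(methoxymethoxy)-1,3-bis(triisopropylsilyloxy)benzene F12. Catalytic HCl in MeOH (40 °C) removes the MOM group, which the aryl TIPS ethers tolerate, and returns 5.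

## Further compounds

F1 | step 6 | 2-hydroxy-5-methoxy-4,6-bis(triisopropylsilyloxy)benzaldehyde | COc1c(O[Si](C(C)C)(C(C)C)C(C)C)cc(O)c(C=O)c1O[Si](C(C)C)(C(C)C)C(C)C
F2 | step 6 | lithium [4-(3-methylbut-2-enyloxy)phenyl]acetylide | [Li]C#Cc1ccc(OCC=C(C)C)cc1
F3 | step 6 | rac-1-[2-hydroxy-5-methoxy-4,6-bis(triisopropylsilyloxy)phenyl]-3-[4-(3-methylbut-2-enyloxy)phenyl]prop-2-yn-1-ol | COc1c(O[Si](C(C)C)(C(C)C)C(C)C)cc(O)c(C(O)C#Cc2ccc(OCC=C(C)C)cc2)c1O[Si](C(C)C)(C(C)C)C(C)C
F4 | step 7 | 3-[4-(benzyloxy)phenyl]-1-[2-hydroxy-5-methoxy-4,6-bis(triisopropylsilyloxy)phenyl]prop-2-yn-1-one | COc1c(O[Si](C(C)C)(C(C)C)C(C)C)cc(O)c(C(=O)C#Cc2ccc(OCc3ccccc3)cc2)c1O[Si](C(C)C)(C(C)C)C(C)C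
F5 | step 7 | (E)-3-[4-(benzyloxy)phenyl]-3-(diethylamino)-1-[2-hydroxy-5-methoxy-4,6-bis(triisopropylsilyloxy)phenyl]prop-2-en-1-one | COc1c(O[Si](C(C)C)(C(C)C)C(C)C)cc(O)c(C(=O)/C=C(/N(CC)CC)c2ccc(OCc3ccccc3)cc2)c1O[Si](C(C)C)(C(C)C)C(C)C
F6 | step 7 | 2-[4-(benzyloxy)phenyl]-6-methoxy-5,7-bis(triisopropylsilyloxy)-4H-chromen-4-one | COc1c(O[Si](C(C)C)(C(C)C)C(C)C)cc2oc(-c3ccc(OCc4ccccc4)cc3)cc(=O)c2c1O[Si](C(C)C)(C(C)C)C(C)C
F7 | step 7 | rac-1a-[4-(benzyloxy)phenyl]-5-methoxy-4,6-bis(triisopropylsilyloxy)-1a,7a-dihydro-7H-oxireno[2,3-b]chromen-7-one (flavone 2,3-epoxide, cis-fused by necessity) | COc1c(O[Si](C(C)C)(C(C)C)C(C)C)cc2OC3(c4ccc(OCc5ccccc5)cc4)OC3C(=O)c2c1O[Si](C(C)C)(C(C)C)C(C)C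
F8 | step 7 | 2-[4-(benzyloxy)phenyl]-3-hydroxy-6-methoxy-5,7-bis(triisopropylsilyloxy)-4H-chromen-4-one | COc1c(O[Si](C(C)C)(C(C)C)C(C)C)cc2oc(-c3ccc(OCc4ccccc4)cc3)c(O)c(=O)c2c1O[Si](C(C)C)(C(C)C)C(C)C
F9 | step 7 | 3-hydroxy-2-(4-hydroxyphenyl)-6-methoxy-5,7-bis(triisopropylsilyloxy)-4H-chromen-4-one | COc1c(O[Si](C(C)C)(C(C)C)C(C)C)cc2oc(-c3ccc(O)cc3)c(O)c(=O)c2c1O[Si](C(C)C)(C(C)C)C(C)C
F10 | step 3 | 2-methoxy-5-(methoxymethoxy)-1,3-bis(triisopropylsilyloxy)benzene | COCOc1cc(O[Si](C(C)C)(C(C)C)C(C)C)c(OC)c(O[Si](C(C)C)(C(C)C)C(C)C)c1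
F11 | step 3 | [2-(methoxymethoxy)-5-methoxy-4,6-bis(triisopropylsilyloxy)phenyl]lithium | COCOc1cc(O[Si](C(C)C)(C(C)C)C(C)C)c(OC)c(O[Si](C(C)C)(C(C)C)C(C)C)c1[Li]
F12 | step 3 | 4-iodo-2-methoxy-5-(methoxymethoxy)-1,3-bis(triisopropylsilyloxy)benzene | COCOc1cc(O[Si](C(C)C)(C(C)C)C(C)C)c(OC)c(O[Si](C(C)C)(C(C)C)C(C)C)c1I
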